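## Retrosynthetic overview

1. The ten-membered carbocycle is closed late by ring-closing metathesis between a C6 vinyl group and a C4 methylidene group, forming the (4Z)-trisubstituted C4=C5 alkene; only desilylation follows.
2. The metathesis diene comes from a zinc Barbier union (C7–C8 bond, exo-methylene lactone revealed) of bromobutenolide fragment A with aldehyde fragment B, then Mitsunobu esterification with (S)-2-methylbutanoic acid (inverts C8) and Shi epoxidation of the C1=C10 alkene.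
3. Fragment A (C5–C7, C11–C13): (S)-5-(hydroxymethyl)oxolan-2-one → vinyl lactone → selenium-mediated α-hydroxymethylation and dehydrogenation → allylic bromide.
4. Fragment B (C8–C10, C1–C4, C14, C15): Negishi carboalumination of a but-3-yn-1-ol ether with ethylene oxide opening (E-alkene), Nozaki–Hiyama–Kishi coupling with a 2-iodoallyl silyl ether, CBS reduction (C3).
5. Ring order: γ-lactone first (carried in fragment A), oxirane second, ten-membered ring last.

Assumption: skeleton atoms carry germacranolide numbers (C1/C10 epoxide, C3 carbinol, C4=C5 alkene, C6 lactone carbinol, C7, C8 ester carbinol, C15 = CH2OH), and the zinc Barbier union is taken to give the 7,8-anti (8S) carbinol, as the closed chair transition state predicts.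

## Route

### Fragment A

Step 1
Reactants: 1 (S)-5-(hydroxymethyl)oxolan-2-one
Product: 2 (S)-5-oxooxolane-2-carbaldehyde
Conditions: DMP, CH2Cl2, 0 °C → rt; filtered, used crude
Reagents that add atoms: none
Why: Dess–Martin oxidation gives the aldehyde under neutral, non-aqueous conditions, so the α-oxygenated stereocentre from the chiral pool is not epimerised.

Step 2
Reactants: 2 (S)-5-oxooxolane-2-carbaldehyde
Product: 3 (S)-5-ethenyloxolan-2-one
Conditions: Ph3PCH3Br, KN(SiMe3)2, THF, 0 °C; then 2, −78 → 0 °C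
Reagents that add atoms: methyltriphenylphosphonium bromide, C[P+](c1ccccc1)(c1ccccc1)c1ccccc1.[Br-]
Why: Wittig methylenation with the salt-free non-stabilised ylide is far faster at the aldehyde than at the lactone carbonyl, and at low temperature it leaves the adjacent stereocentre untouched.

Step 3
Reactants: 3 (S)-5-ethenyloxolan-2-one
Product: 5 (5S)-5-ethenyl-3-(phenylselanyl)oxolan-2-one (both C3 epimers), via lithium enolate 4 (not isolated)
Conditions: LiN(iPr)2, THF, −78 °C; PhSeBr, −78 °C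
Reagents that add atoms: phenylselanyl bromide, Br[Se]c1ccccc1
Why: Kinetic α-deprotonation of the lactone and electrophilic selenenylation of the enolate install the selenium handle; the C3 configuration is irrelevant because it is destroyed in step 5.

Step 4
Reactants: 5 (5S)-5-ethenyl-3-(phenylselanyl)oxolan-2-one
Product: 7 (5S)-5-ethenyl-3-(hydroxymethyl)-3-(phenylselanyl)oxolan-2-one (both C3 epimers), via lithium enolate 6 (not isolated)
Conditions: LiN(iPr)2, THF, −78 °C; CH2O (g), −78 → −40 °C; aq NH4Cl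
Reagents that add atoms: formaldehyde, C=O
Why: The selenium-stabilised enolate undergoes an aldol addition to monomeric formaldehyde, placing the future C13 carbon at the α-position.

Step 5
Reactants: 7 (5S)-5-ethenyl-3-(hydroxymethyl)-3-(phenylselanyl)oxolan-2-one
Product: 9 (R)-5-ethenyl-3-(hydroxymethyl)furan-2(5H)-one, via selenoxide 8 (not isolated)
Conditions: 30% H2O2, pyridine, CH2Cl2, 0 °C → rt
Reagents that add atoms: none
Why: Selenoxide syn-elimination takes a ring C4 hydrogen (elimination towards the oxygen-bearing CH2OH carbon is disfavoured) to give the butenolide; C5 is untouched and its descriptor changes from S to R only through CIP priorities.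

Step 6
Reactants: 9 (R)-5-ethenyl-3-(hydroxymethyl)furan-2(5H)-one
Product: 10 (R)-3-(bromomethyl)-5-ethenylfuran-2(5H)-one
Conditions: CBr4, PPh3, CH2Cl2, 0 °C
Reagents that add atoms: carbon tetrabromide, BrC(Br)(Br)Br
Why: The Appel reaction converts the primary allylic alcohol into the bromide by SN2 displacement under neutral conditions, which avoids base-induced isomerisation of the γ-vinyl butenolide.

### Vinyl iodide reagent

Step 7
Reactants: 11 prop-2-yn-1-ol
Product: 12 2-iodoprop-2-en-1-ol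
Conditions: NaI, Me3SiCl, H2O, MeCN, rt
Reagents that add atoms: sodium iodide, [Na+].[I-]
Why: Hydrogen iodide generated in the flask adds to the terminal alkyne in the Markovnikov sense to give the 2-iodoalkene.

Step 8
Reactants: 12 2-iodoprop-2-en-1-ol
Product: 13 tert-butyl[(2-iodoprop-2-en-1-yl)oxy]dimethylsilane
Conditions: TBSCl, imidazole, DMF, 0 °C → rt
Reagents that add atoms: tert-butyldimethylsilyl chloride, CC(C)(C)[Si](C)(C)Cl
Why: Imidazole-promoted silylation protects the future C15 hydroxyl as a silyl ether that survives every later step up to the final fluoride treatment.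

### Fragment B

Step 9
Reactants: 14 but-3-yn-1-ol
Product: 15 1-[(but-3-yn-1-yloxy)methyl]-4-methoxybenzene
Conditions: NaH, THF/DMF, 0 °C; PMBCl, Bu4NI (cat.), rt
Reagents that add atoms: 4-methoxybenzyl chloride, COc1ccc(CCl)cc1
Why: Williamson etherification masks the future C8 oxygen as a PMB ether that is orthogonal to the silyl ethers introduced later.

Step 10
Reactants: 15 1-[(but-3-yn-1-yloxy)methyl]-4-methoxybenzene
Product: 18 (3E)-6-[(4-methoxybenzyl)oxy]-4-methylhex-3-en-1-ol, via alkenylalane 16 (not isolated), via lithium alkenylaluminate 17 (not isolated)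
Conditions: Me3Al, Cp2ZrCl2 (25 mol %), CH2Cl2, 0 °C → rt; volatiles removed; n-BuLi, THF/hexane, −78 → 0 °C; ethylene oxide, 0 °C → rt; aq Rochelle salt
Reagents that add atoms: trimethylaluminium, C[Al](C)C; ethylene oxide, C1CO1
Why: Negishi zirconium-catalysed carboalumination adds methyl and aluminium syn across the alkyne (methyl on the internal carbon), and the derived aluminate opens ethylene oxide with retention, which fixes the (E)-trisubstituted C1=C10 alkene.

Step 11
Reactants: 18 (3E)-6-[(4-methoxybenzyl)oxy]-4-methylhex-3-en-1-ol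
Product: 19 (3E)-6-[(4-methoxybenzyl)oxy]-4-methylhex-3-enal
Conditions: DMP, CH2Cl2, 0 °C; used crude
Reagents that add atoms: none
Why: Dess–Martin oxidation is mild enough to deliver the β,γ-unsaturated aldehyde without moving the alkene into conjugation.

Step 12
Reactants: 19 (3E)-6-[(4-methoxybenzyl)oxy]-4-methylhex-3-enal; 13 tert-butyl[(2-iodoprop-2-en-1-yl)oxy]dimethylsilane
Product: 21 rac-(5E)-2-{[(tert-butyldimethylsilyl)oxy]methyl}-8-[(4-methoxybenzyl)oxy]-6-methylocta-1,5-dien-3-ol, via alkenylchromium dichloride 20 (not isolated)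
Conditions: CrCl2 (4 equiv), NiCl2 (2 mol %), DMF, rt
Reagents that add atoms: none
Why: In the Nozaki–Hiyama–Kishi reaction the non-basic alkenylchromium adds to the enolisable aldehyde without deprotonating it; the new C3 carbinol is racemic and is corrected in steps 13 and 14.

Step 13
Reactants: 21 rac-(5E)-2-{[(tert-butyldimethylsilyl)oxy]methyl}-8-[(4-methoxybenzyl)oxy]-6-methylocta-1,5-dien-3-ol
Product: 22 (5E)-2-{[(tert-butyldimethylsilyl)oxy]methyl}-8-[(4-methoxybenzyl)oxy]-6-methylocta-1,5-dien-3-one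
Conditions: DMP, CH2Cl2, 0 °C → rt
Reagents that add atoms: none
Why: Dess–Martin oxidation of the allylic alcohol gives the α-substituted enone needed for reagent-controlled reduction, under conditions too mild to isomerise the β,γ-alkene.

Step 14
Reactants: 22 (5E)-2-{[(tert-butyldimethylsilyl)oxy]methyl}-8-[(4-methoxybenzyl)oxy]-6-methylocta-1,5-dien-3-one
Product: 23 (3S,5E)-2-{[(tert-butyldimethylsilyl)oxy]methyl}-8-[(4-methoxybenzyl)oxy]-6-methylocta-1,5-dien-3-ol
Conditions: (R)-2-methyl-CBS-oxazaborolidine (0.5 equiv), catecholborane, toluene, −78 °C; MeOH, aq work-up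
Reagents that add atoms: none
Why: In the Corey–Bakshi–Shibata reduction the α-branched alkenyl group acts as the large substituent, so the (R)-oxazaborolidine delivers hydride to the face that gives the (3S)-allylic alcohol, and catecholborane at −78 °C does not hydroborate the alkenes.

Step 15
Reactants: 23 (3S,5E)-2-{[(tert-butyldimethylsilyl)oxy]methyl}-8-[(4-methoxybenzyl)oxy]-6-methylocta-1,5-dien-3-ol
Product: 24 (3S,5E)-2-{[(tert-butyldimethylsilyl)oxy]methyl}-8-[(4-methoxybenzyl)oxy]-6-methyl-3-[(triethylsilyl)oxy]octa-1,5-diene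
Conditions: TESOTf, 2,6-lutidine, CH2Cl2, −78 °C
Reagents that add atoms: triethylsilyl trifluoromethanesulfonate, CC[Si](CC)(CC)OS(=O)(=O)C(F)(F)F
Why: Silylation with the reactive triflate protects the hindered secondary allylic alcohol as a triethylsilyl ether that is small enough for the later metathesis and is easily removed at the end.

Step 16
Reactants: 24 (3S,5E)-2-{[(tert-butyldimethylsilyl)oxy]methyl}-8-[(4-methoxybenzyl)oxy]-6-methyl-3-[(triethylsilyl)oxy]octa-1,5-diene
Product: 25 (3E,6S)-7-{[(tert-butyldimethylsilyl)oxy]methyl}-3-methyl-6-[(triethylsilyl)oxy]octa-3,7-dien-1-ol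
Conditions: DDQ, CH2Cl2/pH 7 buffer (10:1), 0 °C
Reagents that add atoms: none
Why: Oxidative PMB cleavage by DDQ proceeds through the benzylic oxocarbenium ion and leaves both silyl ethers and both alkenes untouched in buffered medium.

Step 17
Reactants: 25 (3E,6S)-7-{[(tert-butyldimethylsilyl)oxy]methyl}-3-methyl-6-[(triethylsilyl)oxy]octa-3,7-dien-1-ol
Product: 26 (3E,6S)-7-{[(tert-butyldimethylsilyl)oxy]methyl}-3-methyl-6-[(triethylsilyl)oxy]octa-3,7-dienal
Conditions: DMP, CH2Cl2, 0 °C; used crude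
Reagents that add atoms: none
Why: Dess–Martin oxidation gives the β,γ-unsaturated C8 aldehyde without conjugation, and it is used at once in the fragment union.

### Fragment union and endgame

Step 18
Reactants: 26 (3E,6S)-7-{[(tert-butyldimethylsilyl)oxy]methyl}-3-methyl-6-[(triethylsilyl)oxy]octa-3,7-dienal; 10 (R)-3-(bromomethyl)-5-ethenylfuran-2(5H)-one
Product: 28 (4R,5R)-5-ethenyl-4-[(1S,3E,6S)-7-{[(tert-butyldimethylsilyl)oxy]methyl}-1-hydroxy-3-methyl-6-[(triethylsilyl)oxy]octa-3,7-dien-1-yl]-3-methylideneoxolan-2-one, via allylzinc bromide 27 (not isolated)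
Conditions: Zn dust, THF/sat. aq NH4Cl (2:1), 0 °C → rt
Reagents that add atoms: none
Why: In this Barbier allylation the allylzinc attacks through its γ-carbon (SE2′), forming C7–C8 and the exo-methylene lactone; attack anti to the C6 vinyl group sets C7 (trans lactone), and the closed Zimmerman–Traxler chair with the aldehyde chain equatorial gives the 7,8-anti (8S) carbinol.

Step 19
Reactants: 28 (4R,5R)-5-ethenyl-4-[(1S,3E,6S)-7-{[(tert-butyldimethylsilyl)oxy]methyl}-1-hydroxy-3-methyl-6-[(triethylsilyl)oxy]octa-3,7-dien-1-yl]-3-methylideneoxolan-2-one; 29 (S)-2-methylbutanoic acid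
Product: 30 (1R,3E,6S)-7-{[(tert-butyldimethylsilyl)oxy]methyl}-1-[(2R,3R)-2-ethenyl-4-methylidene-5-oxooxolan-3-yl]-3-methyl-6-[(triethylsilyl)oxy]octa-3,7-dien-1-yl (2S)-2-methylbutanoate
Conditions: PPh3, DIAD, toluene, 0 °C → rt
Reagents that add atoms: none
Why: Mitsunobu esterification displaces the activated C8 oxygen by the carboxylate with clean SN2 inversion (8S → 8R), and the acid is never activated at its carbonyl, so its α-stereocentre cannot epimerise.

Step 20
Reactants: 30 (1R,3E,6S)-7-{[(tert-butyldimethylsilyl)oxy]methyl}-1-[(2R,3R)-2-ethenyl-4-methylidene-5-oxooxolan-3-yl]-3-methyl-6-[(triethylsilyl)oxy]octa-3,7-dien-1-yl (2S)-2-methylbutanoate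
Product: 31 (1R)-2-[(2R,3R)-3-[(2S)-3-{[(tert-butyldimethylsilyl)oxy]methyl}-2-[(triethylsilyl)oxy]but-3-en-1-yl]-2-methyloxiran-2-yl]-1-[(2R,3R)-2-ethenyl-4-methylidene-5-oxooxolan-3-yl]ethyl (2S)-2-methylbutanoate
Conditions: D-fructose-derived Shi ketone (1,2:4,5-di-O-isopropylidene-β-D-erythro-2,3-hexodiulo-2,6-pyranose, 0.4 equiv), Oxone (2KHSO5·KHSO4·K2SO4), K2CO3, Bu4NHSO4 (cat.), MeCN/CH2(OMe)2/aq Na2B4O7 buffer, pH 10.5, 0 °C
Reagents that add atoms: potassium peroxymonosulfate, [K+].[O-]S(=O)(=O)OO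
Why: In the Shi asymmetric epoxidation the chiral dioxirane reacts only with the electron-rich trisubstituted (E)-alkene (the vinyl, allylically oxygenated methylidene and acrylate-type alkenes are much slower), and its spiro transition state gives the (1R,10R)-epoxide.

Step 21
Reactants: 31 (1R)-2-[(2R,3R)-3-[(2S)-3-{[(tert-butyldimethylsilyl)oxy]methyl}-2-[(triethylsilyl)oxy]but-3-en-1-yl]-2-methyloxiran-2-yl]-1-[(2R,3R)-2-ethenyl-4-methylidene-5-oxooxolan-3-yl]ethyl (2S)-2-methylbutanoate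
Product: 32 (1R,3S,4Z,6R,7R,8R,10R)-15-[(tert-butyldimethylsilyl)oxy]-1,10-epoxy-8-[(2S)-2-methylbutanoyloxy]-3-[(triethylsilyl)oxy]germacra-4,11(13)-dien-12,6-olide
Conditions: second-generation Grubbs catalyst (H2IMes)(PCy3)Cl2Ru=CHPh (20 mol %), toluene (0.5 mM), 80 °C
Reagents that add atoms: none
Why: In this ring-closing metathesis the ruthenium carbene loads on the monosubstituted vinyl group and closes onto the 1,1-disubstituted alkene with loss of ethylene, and the strained ten-membered ring is expected to form as the ring-cis (4Z) alkene; no stereocentre is touched.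

Step 22
Reactants: 32 (1R,3S,4Z,6R,7R,8R,10R)-15-[(tert-butyldimethylsilyl)oxy]-1,10-epoxy-8-[(2S)-2-methylbutanoyloxy]-3-[(triethylsilyl)oxy]germacra-4,11(13)-dien-12,6-olide
Product: 33 (1R,3S,4Z,6R,7R,8R,10R)-1,10-epoxy-3,15-dihydroxy-8-[(2S)-2-methylbutanoyloxy]germacra-4,11(13)-dien-12,6-olide (CNP0267576.2)
Conditions: HF·pyridine, pyridine, THF, 0 °C → rt
Reagents that add atoms: none
Why: Pyridine-buffered fluoride desilylation removes the triethylsilyl and primary tert-butyldimethylsilyl ethers, and is mild enough that the epoxide, the ester and the α-methylene lactone should survive.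

## Compound list

1 | (S)-5-(hydroxymethyl)oxolan-2-one | O=C1CC[C@@H](CO)O1 | starting material
2 | (S)-5-oxooxolane-2-carbaldehyde | O=C[C@@H]1CCC(=O)O1 | intermediate
3 | (S)-5-ethenyloxolan-2-one | C=C[C@@H]1CCC(=O)O1 | intermediate
4 | lithium (S)-5-ethenyl-4,5-dihydrofuran-2-olate (lithium enolate of 3) | [Li+].[O-]C1=CC[C@@H](C=C)O1 | intermediate
5 | (5S)-5-ethenyl-3-(phenylselanyl)oxolan-2-one (both C3 epimers) | C=C[C@@H]1CC([Se]c2ccccc2)C(=O)O1 | intermediate
6 | lithium (5S)-5-ethenyl-3-(phenylselanyl)-4,5-dihydrofuran-2-olate (lithium enolate of 5) | [Li+].[O-]C1=C([Se]c2ccccc2)C[C@@H](C=C)O1 | intermediate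
7 | (5S)-5-ethenyl-3-(hydroxymethyl)-3-(phenylselanyl)oxolan-2-one (both C3 epimers) | C=C[C@@H]1CC(CO)([Se]c2ccccc2)C(=O)O1 | intermediate
8 | (5S)-5-ethenyl-3-(hydroxymethyl)-3-(phenylseleninyl)oxolan-2-one (selenoxide) | C=C[C@@H]1CC(CO)([Se](=O)c2ccccc2)C(=O)O1 | intermediate
9 | (R)-5-ethenyl-3-(hydroxymethyl)furan-2(5H)-one | C=C[C@@H]1C=C(CO)C(=O)O1 | intermediate
10 | (R)-3-(bromomethyl)-5-ethenylfuran-2(5H)-one (fragment A) | C=C[C@@H]1C=C(CBr)C(=O)O1 | intermediate
11 | prop-2-yn-1-ol | C#CCO | starting material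
12 | 2-iodoprop-2-en-1-ol | C=C(I)CO | intermediate
13 | tert-butyl[(2-iodoprop-2-en-1-yl)oxy]dimethylsilane | C=C(I)CO[Si](C)(C)C(C)(C)C | intermediate
14 | but-3-yn-1-ol | C#CCCO | starting material
15 | 1-[(but-3-yn-1-yloxy)methyl]-4-methoxybenzene | C#CCCOCc1ccc(OC)cc1 | intermediate
16 | {(1E)-4-[(4-methoxybenzyl)oxy]-2-methylbut-1-en-1-yl}dimethylalane | C[Al](C)/C=C(\C)CCOCc1ccc(OC)cc1 | intermediate
17 | lithium butyl{(1E)-4-[(4-methoxybenzyl)oxy]-2-methylbut-1-en-1-yl}dimethylaluminate | [Li+].CCCC[Al-](C)(C)/C=C(\C)CCOCc1ccc(OC)cc1 | intermediate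
18 | (3E)-6-[(4-methoxybenzyl)oxy]-4-methylhex-3-en-1-ol | OCC/C=C(\C)CCOCc1ccc(OC)cc1 | intermediate
19 | (3E)-6-[(4-methoxybenzyl)oxy]-4-methylhex-3-enal | O=CC/C=C(\C)CCOCc1ccc(OC)cc1 | intermediate
20 | dichloro{3-[(tert-butyldimethylsilyl)oxy]prop-1-en-2-yl}chromium (trivalent chromium) | C=C([Cr](Cl)Cl)CO[Si](C)(C)C(C)(C)C | intermediate
21 | rac-(5E)-2-{[(tert-butyldimethylsilyl)oxy]methyl}-8-[(4-methoxybenzyl)oxy]-6-methylocta-1,5-dien-3-ol | C=C(CO[Si](C)(C)C(C)(C)C)C(O)C/C=C(\C)CCOCc1ccc(OC)cc1 | intermediate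
22 | (5E)-2-{[(tert-butyldimethylsilyl)oxy]methyl}-8-[(4-methoxybenzyl)oxy]-6-methylocta-1,5-dien-3-one | C=C(CO[Si](C)(C)C(C)(C)C)C(=O)C/C=C(\C)CCOCc1ccc(OC)cc1 | intermediate
23 | (3S,5E)-2-{[(tert-butyldimethylsilyl)oxy]methyl}-8-[(4-methoxybenzyl)oxy]-6-methylocta-1,5-dien-3-ol | C=C(CO[Si](C)(C)C(C)(C)C)[C@@H](O)C/C=C(\C)CCOCc1ccc(OC)cc1 | intermediate
24 | (3S,5E)-2-{[(tert-butyldimethylsilyl)oxy]methyl}-8-[(4-methoxybenzyl)oxy]-6-methyl-3-[(triethylsilyl)oxy]octa-1,5-diene | C=C(CO[Si](C)(C)C(C)(C)C)[C@@H](O[Si](CC)(CC)CC)C/C=C(\C)CCOCc1ccc(OC)cc1 | intermediate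
25 | (3E,6S)-7-{[(tert-butyldimethylsilyl)oxy]methyl}-3-methyl-6-[(triethylsilyl)oxy]octa-3,7-dien-1-ol | C=C(CO[Si](C)(C)C(C)(C)C)[C@@H](O[Si](CC)(CC)CC)C/C=C(\C)CCO | intermediate
26 | (3E,6S)-7-{[(tert-butyldimethylsilyl)oxy]methyl}-3-methyl-6-[(triethylsilyl)oxy]octa-3,7-dienal (fragment B) | C=C(CO[Si](C)(C)C(C)(C)C)[C@@H](O[Si](CC)(CC)CC)C/C=C(\C)CC=O | intermediate
27 | bromo{[(5R)-5-ethenyl-2-oxo-2,5-dihydrofuran-3-yl]methyl}zinc | C=C[C@@H]1C=C(C[Zn]Br)C(=O)O1 | intermediate
28 | (4R,5R)-5-ethenyl-4-[(1S,3E,6S)-7-{[(tert-butyldimethylsilyl)oxy]methyl}-1-hydroxy-3-methyl-6-[(triethylsilyl)oxy]octa-3,7-dien-1-yl]-3-methylideneoxolan-2-one | C=C1C(=O)O[C@H](C=C)[C@H]1[C@@H](O)C/C(C)=C/C[C@H](O[Si](CC)(CC)CC)C(=C)CO[Si](C)(C)C(C)(C)C | intermediate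
29 | (S)-2-methylbutanoic acid | CC[C@H](C)C(=O)O | starting material
30 | (1R,3E,6S)-7-{[(tert-butyldimethylsilyl)oxy]methyl}-1-[(2R,3R)-2-ethenyl-4-methylidene-5-oxooxolan-3-yl]-3-methyl-6-[(triethylsilyl)oxy]octa-3,7-dien-1-yl (2S)-2-methylbutanoate | C=C1C(=O)O[C@H](C=C)[C@H]1[C@H](OC(=O)[C@@H](C)CC)C/C(C)=C/C[C@H](O[Si](CC)(CC)CC)C(=C)CO[Si](C)(C)C(C)(C)C | intermediate
31 | (1R)-2-[(2R,3R)-3-[(2S)-3-{[(tert-butyldimethylsilyl)oxy]methyl}-2-[(triethylsilyl)oxy]but-3-en-1-yl]-2-methyloxiran-2-yl]-1-[(2R,3R)-2-ethenyl-4-methylidene-5-oxooxolan-3-yl]ethyl (2S)-2-methylbutanoate | C=C1C(=O)O[C@H](C=C)[C@H]1[C@H](OC(=O)[C@@H](C)CC)C[C@@]2(C)O[C@@H]2C[C@H](O[Si](CC)(CC)CC)C(=C)CO[Si](C)(C)C(C)(C)C | intermediate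
32 | (1R,3S,4Z,6R,7R,8R,10R)-15-[(tert-butyldimethylsilyl)oxy]-1,10-epoxy-8-[(2S)-2-methylbutanoyloxy]-3-[(triethylsilyl)oxy]germacra-4,11(13)-dien-12,6-olide | C=C1C(=O)O[C@@H]2/C=C(/CO[Si](C)(C)C(C)(C)C)[C@@H](O[Si](CC)(CC)CC)C[C@H]3O[C@]3(C)C[C@@H](OC(=O)[C@@H](C)CC)[C@@H]12 | intermediate
33 | (1R,3S,4Z,6R,7R,8R,10R)-1,10-epoxy-3,15-dihydroxy-8-[(2S)-2-methylbutanoyloxy]germacra-4,11(13)-dien-12,6-olide (CNP0267576.2) | C=C1C(=O)O[C@@H]2/C=C(/CO)[C@@H](O)C[C@H]3O[C@]3(C)C[C@@H](OC(=O)[C@@H](C)CC)[C@@H]12 | target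

## Step count and risks

Total step count: 22 (fragment A 6 steps, vinyl iodide 13 2 steps, fragment B 9 steps, endgame 5 steps).

Longest linear sequence: 14 steps (steps 9–17 from but-3-yn-1-ol 14, then steps 18–22), which is 14/22 of the total.

Steps most likely to fail:

**Step 21 (ring-closing metathesis).** A strained ten-membered ring with a trisubstituted alkene must form from a 1,1-disubstituted alkene flanked by two silyloxy groups, so oligomerisation or no reaction is possible. The fallback sets out from 31 and comes back to the route at 33. The two silyl ethers are removed first (HF·pyridine, pyridine, THF) to give the free 3,15-diol diene F1. Ring closure is then run on F1 with the same ruthenium carbene at high dilution. The methylidene alkene is now unencumbered and carries a free allylic hydroxyl, which is known to accelerate metathesis, and the product of ring closure is 33 itself.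

**Step 19 (Mitsunobu inversion at C8).** The carbinol is β-branched and has allylic β-hydrogens, so elimination or a sluggish reaction is possible. The fallback sets out from 28 and 29 and comes back at 30. The alcohol is converted (MsCl, Et3N, CH2Cl2, 0 °C) into the C8 methanesulfonate F2 with retention. Acid 29 is converted with Cs2CO3 into cesium (2S)-2-methylbutanoate F3. F2 is then displaced by F3 (18-crown-6, toluene, 80 °C), and this intermolecular SN2 reaction gives the inverted (8R) ester 30.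

**Step 20 (late Shi epoxidation).** Four alkenes and a base-sensitive α-methylene lactone are present at pH 10.5. The fallback sets out from 24 and comes back at 31. The same Shi conditions are applied to 24, whose only reactive alkene is the trisubstituted one, to give the (2R,3R)-epoxy PMB ether F4. DDQ then gives the epoxy alcohol F5, and Dess–Martin oxidation gives the β,γ-epoxy aldehyde F6, which is used at once. Zinc Barbier union of F6 with 10 gives the epoxy carbinol F7 (8S). Mitsunobu esterification of F7 with 29 delivers 31.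

## Further compounds

F1 | step 21 | (1R)-1-[(2R,3R)-2-ethenyl-4-methylidene-5-oxooxolan-3-yl]-2-[(2R,3R)-3-[(2S)-2-hydroxy-3-(hydroxymethyl)but-3-en-1-yl]-2-methyloxiran-2-yl]ethyl (2S)-2-methylbutanoate | C=C1C(=O)O[C@H](C=C)[C@H]1[C@H](OC(=O)[C@@H](C)CC)C[C@@]2(C)O[C@@H]2C[C@H](O)C(=C)CO
F2 | step 19 | (1S,3E,6S)-7-{[(tert-butyldimethylsilyl)oxy]methyl}-1-[(2R,3S)-2-ethenyl-4-methylidene-5-oxooxolan-3-yl]-3-methyl-6-[(triethylsilyl)oxy]octa-3,7-dien-1-yl methanesulfonate | C=C1C(=O)O[C@H](C=C)[C@H]1[C@@H](OS(C)(=O)=O)C/C(C)=C/C[C@H](O[Si](CC)(CC)CC)C(=C)CO[Si](C)(C)C(C)(C)C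
F3 | step 19 | cesium (2S)-2-methylbutanoate | [Cs+].CC[C@H](C)C(=O)[O-]
F4 | step 20 | (2R,3R)-3-[(2S)-3-{[(tert-butyldimethylsilyl)oxy]methyl}-2-[(triethylsilyl)oxy]but-3-en-1-yl]-2-{2-[(4-methoxybenzyl)oxy]ethyl}-2-methyloxirane | C=C(CO[Si](C)(C)C(C)(C)C)[C@@H](O[Si](CC)(CC)CC)C[C@H]1O[C@]1(C)CCOCc1ccc(OC)cc1
F5 | step 20 | 2-[(2R,3R)-3-[(2S)-3-{[(tert-butyldimethylsilyl)oxy]methyl}-2-[(triethylsilyl)oxy]but-3-en-1-yl]-2-methyloxiran-2-yl]ethan-1-ol | C=C(CO[Si](C)(C)C(C)(C)C)[C@@H](O[Si](CC)(CC)CC)C[C@H]1O[C@]1(C)CCO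
F6 | step 20 | 2-[(2R,3R)-3-[(2S)-3-{[(tert-butyldimethylsilyl)oxy]methyl}-2-[(triethylsilyl)oxy]but-3-en-1-yl]-2-methyloxiran-2-yl]acetaldehyde | C=C(CO[Si](C)(C)C(C)(C)C)[C@@H](O[Si](CC)(CC)CC)C[C@H]1O[C@]1(C)CC=O
F7 | step 20 | (4R,5R)-5-ethenyl-4-[(1S)-1-hydroxy-2-[(2R,3R)-3-[(2S)-3-{[(tert-butyldimethylsilyl)oxy]methyl}-2-[(triethylsilyl)oxy]but-3-en-1-yl]-2-methyloxiran-2-yl]ethyl]-3-methylideneoxolan-2-one | C=C1C(=O)O[C@H](C=C)[C@H]1[C@@H](O)C[C@@]2(C)O[C@@H]2C[C@H](O[Si](CC)(CC)CC)C(=C)CO[Si](C)(C)C(C)(C)C
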